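**Strategy.** Ring B is made last. The fully substituted A/C chromone is finished first and carries only an ethynyl group on C2; ring B (C1'–C6'), a hydroquinone with para oxygens on C2' and C5', is then built on it by a chromium-carbene benzannulation that exploits this 1,4-dioxygen pattern. In one operation the alkyne, an alkenylcarbene and one CO ligand join through C5'–C6', C1'–C2' and C2'–C3': C5'–OBn comes from the carbene carbon, C2'–OH from CO. The precursor is 2-ethynyl-5,6,7,8-tetramethoxychromone. Its partner is a benzyloxycarbene complex whose vinyl group carries a trans-trimethylsilyl group, a stable stand-in for the polymerisation-prone parent vinyl complex. BCl3 finally frees 5-OH and 5'-OH.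

Key step: step 9

Remark: the target has no stereocentre and is achiral, so no enantiocontrol is needed; the only stereodescriptor in the route is the E alkene of the carbene building block.

Step 1
Reactants: 1 2,3,4-trimethoxybenzaldehyde
Product: 3 2,3,4-trimethoxyphenol, via aryl formate 2 (not isolated)
Conditions: 30% H2O2, cat. H2SO4, MeOH, rt
Reagents that add atoms: hydrogen peroxide, OO
Why: Acid-catalysed Dakin (Baeyer–Villiger-type) oxidation, in which the electron-rich aryl group migrates to peroxide oxygen and the formate is methanolysed in the same pot.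

Step 2
Reactants: 3 2,3,4-trimethoxyphenol
Product: 4 1,2,3,4-tetramethoxybenzene
Conditions: MeI, K2CO3, acetone, reflux
Reagents that add atoms: iodomethane, CI
Why: Williamson O-methylation of the phenoxide under standard carbonate conditions.

Step 3
Reactants: 4 1,2,3,4-tetramethoxybenzene
Product: 7 2,3,4,5-tetramethoxyphenol, via aryllithium 5 (not isolated), via dimethyl arylboronate 6 (not isolated)
Conditions: n-BuLi, TMEDA, THF, 0 °C; B(OMe)3, −78 °C → rt; 30% H2O2, AcOH, 0 °C
Reagents that add atoms: hydrogen peroxide, OO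
Why: Methoxy-directed ortho-lithiation (the two free ring positions are equivalent), borylation and oxidative boron-to-oxygen aryl shift should replace H by OH in one pot.

Step 4
Reactants: 7 2,3,4,5-tetramethoxyphenol
Product: 8 1-(2-hydroxy-3,4,5,6-tetramethoxyphenyl)ethan-1-one
Conditions: AcOH, BF3·OEt2, 90 °C; aq. work-up
Reagents that add atoms: acetic acid, CC(=O)O
Why: BF3-mediated Friedel–Crafts (Fries-type) C-acetylation can only enter the single free ring position, ortho to the phenol, whose hydroxyl then chelates the new ketone.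

Step 5
Reactants: 8 1-(2-hydroxy-3,4,5,6-tetramethoxyphenyl)ethan-1-one; 9 ethyl 2,2-diethoxyacetate
Product: 12 5,6,7,8-tetramethoxy-4-oxo-4H-chromene-2-carbaldehyde, via β-diketone 10 (not isolated), via chromone diethyl acetal 11 (not isolated)
Conditions: NaH, THF, 65 °C; AcOH, cat. H2SO4, 60 °C; 3 M aq. HCl, 50 °C
Reagents that add atoms: none
Why: Crossed Claisen condensation of the ketone dianion with the non-enolisable ester gives the 1,3-diketone, acid cyclodehydration closes the γ-pyrone (classical chromone synthesis) and aqueous acid unmasks the acetal.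

Step 6
Reactants: 12 5,6,7,8-tetramethoxy-4-oxo-4H-chromene-2-carbaldehyde; 13 dimethyl (1-diazo-2-oxopropyl)phosphonate (Ohira–Bestmann reagent)
Product: 14 2-ethynyl-5,6,7,8-tetramethoxy-4H-chromen-4-one
Conditions: K2CO3, MeOH, 0 °C → rt, short reaction time
Reagents that add atoms: none
Why: Seyferth–Gilbert homologation with the Ohira–Bestmann reagent converts the heteroaryl-type aldehyde into the terminal alkyne under mild carbonate conditions, kept cold and short because chromones are base-sensitive.

Step 7
Reactants: 15 (E)-(2-bromovinyl)trimethylsilane; 16 chromium hexacarbonyl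
Product: 19 tetramethylammonium pentacarbonyl[(E)-3-(trimethylsilyl)acryloyl]chromate, via silylvinyllithium 17 (not isolated), via lithium acylchromate 18 (not isolated)
Conditions: t-BuLi (2 equiv), Et2O, −78 °C; Cr(CO)6, Et2O, −78 °C → rt; Me4NBr, H2O
Reagents that add atoms: tetramethylammonium bromide, C[N+](C)(C)C.[Br-]
Why: Stereoretentive bromine–lithium exchange gives the (E)-vinyllithium, which adds to a CO ligand (acylmetalate stage of the Fischer carbene synthesis), and cation metathesis gives a salt that can be isolated.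

Step 8
Reactants: 19 tetramethylammonium pentacarbonyl[(E)-3-(trimethylsilyl)acryloyl]chromate
Product: 21 pentacarbonyl{benzyloxy[(E)-2-(trimethylsilyl)vinyl]carbene}chromium(0), via acetoxycarbene complex 20 (not isolated)
Conditions: AcBr, CH2Cl2, −40 °C; BnOH, −40 → 0 °C
Reagents that add atoms: benzyl alcohol, OCc1ccccc1
Why: O-Acylation of the acylmetalate gives a highly electrophilic acyloxycarbene, and addition–elimination of benzyl alcohol at the carbene carbon (alkoxy exchange) installs the benzyl ether that simple alkylation would not, the β-silyl group shielding the alkene from conjugate addition.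

Step 9
Reactants: 14 2-ethynyl-5,6,7,8-tetramethoxy-4H-chromen-4-one; 21 pentacarbonyl{benzyloxy[(E)-2-(trimethylsilyl)vinyl]carbene}chromium(0)
Product: 24 2-[5-(benzyloxy)-2-hydroxyphenyl]-5,6,7,8-tetramethoxy-4H-chromen-4-one, via tricarbonylchromium arene complex 22 (not isolated), via aryl trimethylsilyl ether 23 (not isolated)
Conditions: 21 (1.5 equiv), THF, 50 °C, Ar; air, MeCN, rt; 1 M aq. HCl, THF, rt
Reagents that add atoms: none
Why: Thermal loss of CO from 21 lets the alkyne of 14 insert into Cr=C to give an η3-vinylcarbene, CO insertion gives a chromium-bound dienylketene, and ring closure gives a cyclohexa-2,4-dienone whose C3' carries H and SiMe3. A 1,3-shift of silicon from C3' to the C2' oxygen aromatises the ring to 22, air strips Cr(CO)3 to give 23, and dilute acid cleaves the labile aryl silyl ether to 24. The closest known reaction is the Dötz benzannulation of trans-β-silylvinyl alkoxycarbene chromium complexes with terminal alkynes, in which the silyl group stabilises the vinyl complex and ends on the phenol oxygen. Ring B closes by thermal 6π-electrocyclisation of the dienylketene, which forms C2'–C3' after the two insertions have made C5'–C6' and C1'–C2'. No stereocentre is formed. The step needs the chromonyl-bearing alkyne carbon to bond to the CO-derived carbon, which the terminal alkyne secures because its larger substituent is placed away from the original carbene carbon during insertion; the electron-poor, chromone-conjugated alkyne is the main uncertainty.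

Step 10
Reactants: 24 2-[5-(benzyloxy)-2-hydroxyphenyl]-5,6,7,8-tetramethoxy-4H-chromen-4-one
Product: 25 5,2',5'-trihydroxy-6,7,8-trimethoxyflavone
Conditions: BCl3 (4 equiv), pentamethylbenzene, CH2Cl2, −78 → 0 °C; MeOH, 1 M aq. HCl
Reagents that add atoms: none
Why: Lewis-acid ether cleavage, in which BCl3 removes the aryl benzyl ether with pentamethylbenzene trapping the benzyl cation, and on warming the boron chelate at C4=O delivers chloride only to the peri 5-O-methyl group, so the 6-, 7- and 8-methoxy groups should survive.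

**Compound list**

1 | 2,3,4-trimethoxybenzaldehyde | COc1ccc(C=O)c(OC)c1OC | starting material
2 | 2,3,4-trimethoxyphenyl formate | COc1ccc(OC=O)c(OC)c1OC | intermediate
3 | 2,3,4-trimethoxyphenol | COc1ccc(O)c(OC)c1OC | intermediate
4 | 1,2,3,4-tetramethoxybenzene | COc1ccc(OC)c(OC)c1OC | intermediate
5 | (2,3,4,5-tetramethoxyphenyl)lithium | [Li]c1cc(OC)c(OC)c(OC)c1OC | intermediate
6 | dimethyl (2,3,4,5-tetramethoxyphenyl)boronate | COB(OC)c1cc(OC)c(OC)c(OC)c1OC | intermediate
7 | 2,3,4,5-tetramethoxyphenol | Oc1cc(OC)c(OC)c(OC)c1OC | intermediate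
8 | 1-(2-hydroxy-3,4,5,6-tetramethoxyphenyl)ethan-1-one | CC(=O)c1c(O)c(OC)c(OC)c(OC)c1OC | intermediate
9 | ethyl 2,2-diethoxyacetate | CCOC(=O)C(OCC)OCC | starting material
10 | 4,4-diethoxy-1-(2-hydroxy-3,4,5,6-tetramethoxyphenyl)butane-1,3-dione | CCOC(OCC)C(=O)CC(=O)c1c(O)c(OC)c(OC)c(OC)c1OC | intermediate
11 | 2-(diethoxymethyl)-5,6,7,8-tetramethoxy-4H-chromen-4-one | CCOC(OCC)c1cc(=O)c2c(OC)c(OC)c(OC)c(OC)c2o1 | intermediate
12 | 5,6,7,8-tetramethoxy-4-oxo-4H-chromene-2-carbaldehyde | O=Cc1cc(=O)c2c(OC)c(OC)c(OC)c(OC)c2o1 | intermediate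
13 | dimethyl (1-diazo-2-oxopropyl)phosphonate | CC(=O)C(=[N+]=[N-])P(=O)(OC)OC | starting material
14 | 2-ethynyl-5,6,7,8-tetramethoxy-4H-chromen-4-one | C#Cc1cc(=O)c2c(OC)c(OC)c(OC)c(OC)c2o1 | intermediate
15 | (E)-(2-bromovinyl)trimethylsilane | C[Si](C)(C)/C=C/Br | starting material
16 | chromium hexacarbonyl | O=C=[Cr](=C=O)(=C=O)(=C=O)(=C=O)=C=O | starting material
17 | (E)-[2-(trimethylsilyl)vinyl]lithium | C[Si](C)(C)/C=C/[Li] | intermediate
18 | lithium pentacarbonyl[(E)-3-(trimethylsilyl)acryloyl]chromate | [Li+].[O-]C(/C=C/[Si](C)(C)C)=[Cr](=C=O)(=C=O)(=C=O)(=C=O)=C=O | intermediate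
19 | tetramethylammonium pentacarbonyl[(E)-3-(trimethylsilyl)acryloyl]chromate | C[N+](C)(C)C.[O-]C(/C=C/[Si](C)(C)C)=[Cr](=C=O)(=C=O)(=C=O)(=C=O)=C=O | intermediate
20 | pentacarbonyl{acetoxy[(E)-2-(trimethylsilyl)vinyl]carbene}chromium(0) | CC(=O)OC(/C=C/[Si](C)(C)C)=[Cr](=C=O)(=C=O)(=C=O)(=C=O)=C=O | intermediate
21 | pentacarbonyl{benzyloxy[(E)-2-(trimethylsilyl)vinyl]carbene}chromium(0) | C[Si](C)(C)/C=C/C(OCc1ccccc1)=[Cr](=C=O)(=C=O)(=C=O)(=C=O)=C=O | intermediate
22 | tricarbonyl(η6-arene)chromium complex of 23, chromium on ring B (SMILES written as arene plus Cr(CO)3 fragment) | C[Si](C)(C)Oc1ccc(OCc2ccccc2)cc1-c1cc(=O)c2c(OC)c(OC)c(OC)c(OC)c2o1.O=C=[Cr](=C=O)=C=O | intermediate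
23 | 2-[5-(benzyloxy)-2-(trimethylsilyloxy)phenyl]-5,6,7,8-tetramethoxy-4H-chromen-4-one | C[Si](C)(C)Oc1ccc(OCc2ccccc2)cc1-c1cc(=O)c2c(OC)c(OC)c(OC)c(OC)c2o1 | intermediate
24 | 2-[5-(benzyloxy)-2-hydroxyphenyl]-5,6,7,8-tetramethoxy-4H-chromen-4-one | Oc1ccc(OCc2ccccc2)cc1-c1cc(=O)c2c(OC)c(OC)c(OC)c(OC)c2o1 | intermediate
25 | 5,2',5'-trihydroxy-6,7,8-trimethoxyflavone (achiral) | COc1c(OC)c(O)c2c(=O)cc(-c3cc(O)ccc3O)oc2c1OC | target

**Count and risks**

Total step count: 10. Longest linear sequence: 8 steps (steps 1–6, 9 and 10); the carbene branch (steps 7 and 8) joins at step 9.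

Steps most likely to fail:

Step 9. Alkyne insertion may be slow or unselective because the alkyne is conjugated to the electron-poor pyranone. The vinylcarbene or vinylketene intermediates may be diverted to cyclobutenone, furan or five-membered-ring products, the alkyne may oligomerise at chromium, or silicon may fail to migrate cleanly from carbon to oxygen. The fallback gives up the annulation and builds ring C onto a ready-made ring B. It sets out from 8: Claisen–Schmidt condensation with commercial 2,5-bis(benzyloxy)benzaldehyde (KOH, EtOH, rt) should give (E)-3-[2,5-bis(benzyloxy)phenyl]-1-(2-hydroxy-3,4,5,6-tetramethoxyphenyl)prop-2-en-1-one F1. Oxidative cyclisation with catalytic I2 in DMSO at 130 °C should give 2-[2,5-bis(benzyloxy)phenyl]-5,6,7,8-tetramethoxy-4H-chromen-4-one F2. Treatment with BCl3 and pentamethylbenzene under the conditions of step 10 removes both benzyl groups and the 5-O-methyl group, and the fallback comes back to the route at 25.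

Step 6. Methoxide or methanol may add to C2 of the pyranone or to the newly formed conjugated alkyne, or the diazophosphonate anion may add across C2=C3, in competition with homologation. The fallback brings the alkyne in with the acylating partner and sets out from 8. Acylation of its lithium dianion (LiHMDS, THF, −78 °C) with commercial ethyl 3-(trimethylsilyl)propiolate should give 1-(2-hydroxy-3,4,5,6-tetramethoxyphenyl)-5-(trimethylsilyl)pent-4-yne-1,3-dione F3. Cyclodehydration with catalytic H2SO4 in AcOH should give 5,6,7,8-tetramethoxy-2-[(trimethylsilyl)ethynyl]-4H-chromen-4-one F4. Desilylation with TBAF buffered by AcOH (THF, 0 °C) comes back to the route at 14.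

Step 10. Once the boron chelate at O5 has formed, demethylation may run on to O6, the benzyl cation may alkylate the electron-rich ring B, or the hydroquinone may be oxidised by air during work-up. The fallback separates the two cleavages and sets out from 24. Hydrogenolysis (H2, Pd/C, EtOAc–MeOH, rt) should give 2-(2,5-dihydroxyphenyl)-5,6,7,8-tetramethoxy-4H-chromen-4-one F5. Chelation-controlled demethylation of the 5-methoxy group with AlCl3 in MeCN (rt to 50 °C, under argon) comes back to the route at 25.

**Further compounds**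

F1 | step 9 | (E)-3-[2,5-bis(benzyloxy)phenyl]-1-(2-hydroxy-3,4,5,6-tetramethoxyphenyl)prop-2-en-1-one | O=C(/C=C/c1cc(OCc2ccccc2)ccc1OCc1ccccc1)c1c(O)c(OC)c(OC)c(OC)c1OC
F2 | step 9 | 2-[2,5-bis(benzyloxy)phenyl]-5,6,7,8-tetramethoxy-4H-chromen-4-one | O=c1cc(-c2cc(OCc3ccccc3)ccc2OCc2ccccc2)oc2c(OC)c(OC)c(OC)c(OC)c12
F3 | step 6 | 1-(2-hydroxy-3,4,5,6-tetramethoxyphenyl)-5-(trimethylsilyl)pent-4-yne-1,3-dione | C[Si](C)(C)C#CC(=O)CC(=O)c1c(O)c(OC)c(OC)c(OC)c1OC
F4 | step 6 | 5,6,7,8-tetramethoxy-2-[(trimethylsilyl)ethynyl]-4H-chromen-4-one | C[Si](C)(C)C#Cc1cc(=O)c2c(OC)c(OC)c(OC)c(OC)c2o1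
F5 | step 10 | 2-(2,5-dihydroxyphenyl)-5,6,7,8-tetramethoxy-4H-chromen-4-one | COc1c(OC)c(OC)c2c(=O)cc(-c3cc(O)ccc3O)oc2c1OC
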